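(All runs come from a simulation for substances that don't exist; noise was put on by code.)

- In a one-step world a substrate meets its partner and the rate is the product of the two amounts. We try this on the pool of left-handed and right-handed substrate together, taking one coupling partner per substrate.

| flask | left-handed substrate | right-handed substrate | coupling partner | free catalyst | remark | time |
|---|---|---|---|---|---|---|
| elm | 0.34 M | 0.34 M | 1.5 M | 0.82 mM | run made earlier |  |
| oak | 0.51 M | 0.51 M | 1.5 M | 0.82 mM | run made earlier |  |
| flask | 0.68 M | 0.68 M | 1.50 M | 0.82 mM |  | 15 h |

- elm (time / h: left-handed product / %, right-handed product / %): 1.00: 26.1, 4.1; 3.00: 39.3, 19.1; 5.00: 45.0, 29.2; 8.00: 46.9, 38.9; 10.0: 50.0, 44.0; 15.0: 49.6, 47.5; 20.0: 49.6, 49.1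
- oak (time / h: left-handed product / %, right-handed product / %): 1.00: 25.6, 5.6; 3.00: 40.1, 18.2; 5.00: 43.0, 28.6; 8.00: 45.4, 35.6; 10.0: 46.9, 40.6; 15.0: 46.5, 45.9; 20.0: 49.6, 47.8

(standard deviation of a reading: 1 percentage point)

1. excess of left-handed product over right-handed product in the product at 1.5 h
2. excess of left-handed product over right-handed product in the product at 15 h
3. part of the left-handed substrate and right-handed substrate charged together that has reacted at 15 h

- free catalyst is single-handed; left-handed substrate and right-handed substrate are mirror images of each other, charged as a racemate, each of them at the stated concentration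
- an excess is the difference of the two amounts in percent of their sum
- an excess is below zero if the other one leads

- Pool and partner then fall together, so the surplus, partner charged minus pool charged, stays fixed through a run: 0.820 M in elm, 0.480 M in oak, 0.140 M in the flask. All three are charged with 0.82 mM of free catalyst.
- Under this rate, the logarithm of partner over pool climbs in a straight line. At 10.0 h, the two product readings add up to 94.0% reacted in elm and 87.5% in oak. These give 0.275 M⁻¹ h⁻¹ and 0.245 M⁻¹ h⁻¹, with a mean of 0.260 M⁻¹ h⁻¹. This mean is our pool constant, the hourly climb of that logarithm divided by the surplus.
- Our first way carries the pool constant to the flask and gives 88.6% reacted at 15 h.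
- Our second way uses other readings and no rate law. The charges are evenly spaced, so a straight line through the elm and oak conversions at 15.0 h gives 87.7%.
- The two ways differ by 0.90 percentage points, less than the 1 point scatter of a single reading, so we commit to 88.6%. The pool does not separate the hands, so we give no number for either excess.
- The forecast gives an excess of left-handed product of 52% (42% to 60%) at 1.5 h and 6% (2% to 12%) at 15 h, with 88% (79% to 94%) reacted at 15 h, noting that “partner depletion may cut this further”.
- The flask gives excesses of 57.8% at 1.5 h and 2.48% at 15 h, with 87.9% reacted at 15 h.

    left-handed substrate ⇌ right-handed substrate (k = 0.400 h⁻¹)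
    left-handed product ⇌ right-handed product (k = 0.260 h⁻¹)
    free catalyst → spent catalyst (k = 0.0610 h⁻¹)
    2 free catalyst ⇌ resting dimer, settled at all times (K = 3600 M⁻¹)
    coupling partner + free catalyst + left-handed substrate → free catalyst + left-handed product (k = 2300 M⁻² h⁻¹)
    coupling partner + free catalyst + right-handed substrate → free catalyst + right-handed product (k = 82.0 M⁻² h⁻¹)

- Read back through the same logarithm, the flask's 87.9% gives a pool constant of 0.246 M⁻¹ h⁻¹. The neighbour flask has the same charges except for 0.90 M of coupling partner, which is less than its pool. Partner is there the limiting reagent, covering 66.2% of the pool, and the surplus is −0.460 M. With 0.260 M⁻¹ h⁻¹, the reckoning gives 62.0% reacted at 15 h. That neighbour flask gives 62.4% reacted, with 5.7% of its coupling partner left.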